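Side-chain carbons are numbered C1' (benzylic) to C17'; the carbinol is C15'. The route rests on cutting C11'–C12' in the unbranched tether. C12' is 1,4-related to the C15' hydroxyl, so C12'≡C13' can be carried as the terminal alkyne of (S)-hex-5-yn-3-ol, obtained from (S)-1,2-epoxybutane, which fixes C15'. The key step alkylates the O,C-dilithio derivative of this unprotected alkynol with a dibenzyl-protected 5-(11-bromoundecyl)resorcinol, joining both halves without any protecting group on the alcohol. One final hydrogenation then saturates the alkyne and frees both phenols of the resorcinol ring.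

Key step: step 3

Remark: 1,3-bis(benzyloxy)-5-bromobenzene (5) is assumed to be purchasable as a catalogue compound.

Step 1
Reactants: 1 (S)-1,2-epoxybutane; 2 lithium acetylide–ethylenediamine complex
Product: 3 (S)-hex-5-yn-3-ol
Conditions: 2 (1.5 equiv), DMSO, 0 °C → rt; then H2O
Reagents that add atoms: none
Why: SN2 ring opening of the terminal epoxide by the acetylide at the unsubstituted CH2 (epoxide alkynylation) does not touch the C–O bond of the stereocentre, so the S configuration of 1 should pass unchanged into 3.

Step 2
Reactants: 4 11-bromoundec-1-ene; 5 1,3-bis(benzyloxy)-5-bromobenzene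
Product: 7 1,3-bis(benzyloxy)-5-(11-bromoundecyl)benzene, via B-(11-bromoundecyl)-9-BBN 6 (not isolated)
Conditions: 9-BBN, THF, 0 °C → rt; then 5, Pd(dppf)Cl2 (3 mol%), aq. K3PO4, THF/DMF, 60 °C
Reagents that add atoms: none
Why: Anti-Markovnikov hydroboration of the terminal alkene followed by B-alkyl Suzuki–Miyaura coupling, in which Pd(0)/dppf should insert into the C(sp2)–Br bond of 5 much faster than into the primary C(sp3)–Br bond, which is thereby kept for the key step.

Step 3
Reactants: 3 (S)-hex-5-yn-3-ol; 7 1,3-bis(benzyloxy)-5-(11-bromoundecyl)benzene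
Product: 9 (3S)-17-[3,5-bis(benzyloxy)phenyl]heptadec-5-yn-3-ol, via dilithiated alkynol 8 (not isolated)
Conditions: 3 (1.5 equiv), n-BuLi (1.95 equiv per 3), THF, –78 → –20 °C; then 7 (1.0 equiv), DMPU, –20 °C → rt; H2O
Reagents that add atoms: none
Why: Two equivalents of n-BuLi remove first the O–H and then the C(sp)–H of 3; the alkynyllithium carbon of dianion 8, its more basic and far more nucleophilic site, should displace bromide from the unhindered primary C11' of 7 in an SN2 reaction that DMPU accelerates by breaking up lithium aggregates, forming C11'–C12'. The closest known reaction type is the C-alkylation of dilithiated propargylic and homopropargylic alcohols with primary alkyl bromides, a standard operation in long-chain lipid and pheromone synthesis. No ring is closed and no stereocentre is formed; the C15' carbinol carbon has no acidic hydrogen and should keep the S configuration set by the epoxide. The selectivity needed is C- over O-alkylation and substitution over E2: the hindered, tightly aggregated secondary lithium alkoxide is a poor nucleophile beside the acetylide, and the slim acetylide has little tendency to eliminate an unbranched primary bromide. Because n-BuLi is kept just below two equivalents per 3, none should remain to metalate the benzyl ethers or exchange the bromide of 7.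

Step 4
Reactants: 9 (3S)-17-[3,5-bis(benzyloxy)phenyl]heptadec-5-yn-3-ol
Product: 10 Hansfordiol C, 5-[(15S)-15-hydroxyheptadecyl]benzene-1,3-diol
Conditions: H2 (1–3 bar), 10% Pd/C, EtOAc/EtOH, rt
Reagents that add atoms: none
Why: Heterogeneous catalytic hydrogenation should saturate the C12'≡C13' alkyne and hydrogenolyse both benzyl aryl ethers in one operation, while the C15' carbinol, neither benzylic nor propargylic, is inert and keeps its S configuration.

Compound list
1 | (S)-1,2-epoxybutane, (2S)-2-ethyloxirane | CC[C@H]1CO1 | starting material
2 | lithium acetylide–ethylenediamine complex | [Li+].[C-]#C.NCCN | starting material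
3 | (S)-hex-5-yn-3-ol | CC[C@H](O)CC#C | intermediate
4 | 11-bromoundec-1-ene | C=CCCCCCCCCCBr | starting material
5 | 1,3-bis(benzyloxy)-5-bromobenzene | Brc1cc(OCc2ccccc2)cc(OCc2ccccc2)c1 | starting material
6 | 9-(11-bromoundecyl)-9-borabicyclo[3.3.1]nonane, B-(11-bromoundecyl)-9-BBN | BrCCCCCCCCCCCB1C2CCCC1CCC2 | intermediate
7 | 1,3-bis(benzyloxy)-5-(11-bromoundecyl)benzene | BrCCCCCCCCCCCc1cc(OCc2ccccc2)cc(OCc2ccccc2)c1 | intermediate
8 | dilithiated alkynol, lithium (3S)-6-lithiohex-5-yn-3-olate | CC[C@H](O[Li])CC#C[Li] | intermediate
9 | (3S)-17-[3,5-bis(benzyloxy)phenyl]heptadec-5-yn-3-ol | CC[C@H](O)CC#CCCCCCCCCCCCc1cc(OCc2ccccc2)cc(OCc2ccccc2)c1 | intermediate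
10 | Hansfordiol C, 5-[(15S)-15-hydroxyheptadecyl]benzene-1,3-diol | CC[C@H](O)CCCCCCCCCCCCCCc1cc(O)cc(O)c1 | target

Total step count: 4
Longest linear sequence: 3 steps (1 → 3 → 9 → 10; the branch 4 + 5 → 7 → 9 → 10 is equally long)

Steps most likely to fail

Step 3 (key step). What may go wrong: sluggish alkylation of the aggregated dianion, with competing O-alkylation of the alkoxide or E2 elimination of the bromide once the mixture is warmed. The fallback forms the same C11'–C12' bond by an alkyl–alkyl Suzuki coupling; it sets out from 1 and 7 and comes back to the route at 10. Epoxide 1 would be opened with vinylmagnesium bromide (CuI cat., THF, –30 °C) to (S)-hex-5-en-3-ol F1, which would be benzylated (NaH, BnBr, DMF) to (4S)-4-(benzyloxy)hex-1-ene F2. Hydroboration with 9-BBN would give the B-alkyl borane F3, which would be coupled in the same flask with bromide 7 (Pd(OAc)2, PCy3, K3PO4·H2O, THF, rt) to the tribenzyl ether 1,3-bis(benzyloxy)-5-[(15S)-15-(benzyloxy)heptadecyl]benzene F4. Hydrogenolysis of F4 (H2, Pd/C) should then give 10 directly.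

Step 2. What may go wrong: loss of the primary bromide during the coupling (hydrolysis or elimination by the aqueous base, or insertion of palladium into the C(sp3)–Br bond), or protodeboronation of the alkylborane, leading to mixtures that are hard to separate. The fallback is a copper-catalysed Grignard alkylation; it sets out from 5 and comes back at 7. Aryl bromide 5 would be converted with magnesium in THF into 3,5-bis(benzyloxy)phenylmagnesium bromide F5. F5 would be added slowly to an excess of purchased 1,11-dibromoundecane (BrCCCCCCCCCCCBr, 3 equiv) with catalytic Li2CuCl4 in THF at –10 °C → rt. Monosubstitution should give 7, and the excess dibromide would be recovered by distillation.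

Step 1. What may go wrong: loss of the volatile, water-soluble alkynol during isolation from DMSO, or base-induced migration of the terminal triple bond on prolonged contact with the amine complex. The fallback is a Lewis-acid-mediated opening with a silyl-masked alkyne; it sets out from 1 and comes back at 3. Lithium (trimethylsilyl)acetylide (from trimethylsilylacetylene and n-BuLi, THF, –78 °C) would open 1 in the presence of BF3·OEt2 to give the less volatile (3S)-6-(trimethylsilyl)hex-5-yn-3-ol F6. F6 could be purified by chromatography and desilylated (K2CO3, MeOH, rt) to 3.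

Further compounds
F1 | step 3 | (S)-hex-5-en-3-ol | CC[C@H](O)CC=C
F2 | step 3 | (4S)-4-(benzyloxy)hex-1-ene | CC[C@H](OCc1ccccc1)CC=C
F3 | step 3 | 9-[(4S)-4-(benzyloxy)hexyl]-9-borabicyclo[3.3.1]nonane | CC[C@H](OCc1ccccc1)CCCB1C2CCCC1CCC2
F4 | step 3 | 1,3-bis(benzyloxy)-5-[(15S)-15-(benzyloxy)heptadecyl]benzene | CC[C@H](OCc1ccccc1)CCCCCCCCCCCCCCc1cc(OCc2ccccc2)cc(OCc2ccccc2)c1
F5 | step 2 | 3,5-bis(benzyloxy)phenylmagnesium bromide | Br[Mg]c1cc(OCc2ccccc2)cc(OCc2ccccc2)c1
F6 | step 1 | (3S)-6-(trimethylsilyl)hex-5-yn-3-ol | CC[C@H](O)CC#C[Si](C)(C)C
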